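The numbers in the tables stem from a simulated flask for an exercise, and the scatter is random.

**Maple's leftover.** Maple still holds 59 % of its L at 3.00 min. The new flask has maple's J but a smaller charge of Q, [Q] 0.0500 M against 0.075 M.

all flasks: L 0.050 M

| charge | J | Q | remark | time |
|---|---|---|---|---|
| elm | 0.10 M | 0.050 M | run made earlier |  |
| alder | 0.17 M | 0.050 M | run made earlier |  |
| maple | 0.075 M | 0.075 M | run made earlier |  |
| flask | 0.0750 M | 0.0500 M |  | 2.5 min |

| run | time / min | Z / % | L / % |
|---|---|---|---|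
| elm | 0.167 | 21 | 74 |
| elm | 0.200 | 26 | 70 |
| elm | 0.333 | 27 | 60 |
| elm | 0.667 | 26 | 48 |
| elm | 1.00 | 24 | 37 |
| elm | 2.00 | 12 | 25 |
| elm | 3.00 | 15 | 20 |
| alder | 0.167 | 34 | 60 |
| alder | 0.200 | 39 | 57 |
| alder | 0.333 | 41 | 43 |
| alder | 0.667 | 39 | 22 |
| alder | 1.00 | 30 | 11 |
| alder | 2.00 | 17 | 4 |
| alder | 3.00 | 13 | 2 |
| maple | 0.167 | 14 | 87 |
| maple | 0.250 | 19 | 77 |
| maple | 0.667 | 15 | 65 |
| maple | 1.33 | 14 | 63 |
| maple | 3.00 | 5 | 59 |

(standard deviation of a reading: 2 percentage points)

* the best time, 2.5 min at the latest, for Z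
* the amount of Z, in percent of the L charged, at that time



**Selectivity factor.** Own reckoning lets J feed both L and Q, takes each as first order in itself, and takes J, the limiting reagent, as used up in maple. Maple's L then took 0.0205 M of J and its Q took 0.0545 M, so 27.3 % of maple's Q is left. Maple gives 2.46 for S, the selectivity factor: ln of the fraction of Q left over ln of the fraction of L left.

**Two rounds.** The first answer for the flask is maple's pair of leftovers. With Q at 27.3 %, the J balance leaves L at 22.7 %, and the mean with maple's L is 40.8 %. Put back through S, that mean leaves Q at 11.0 % and L at 38.9 %. The new mean is 39.9 % of L left.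

**Peak Z.** Maple's highest reading is 19 % and elm's is 27 %. Elm's J equals its L plus Q, so its reckoned leftover, once J is used up, is zero. Interpolating on the leftover gives 21.6 %. This reckoning gives no time.

**The forecast.** It says 21 % at 0.3 min: “Waiting longer gains nothing”.

**The flask.** Z reaches 21.8 % at 0.448 min. It reads 21.5 % at 0.358 min and 20.6 % at 0.672 min, a flat top.

    Z ⇌ X (K = 7.30, k = 0.0300 s⁻¹)
    L + J → Z (k = 0.380 M⁻¹ s⁻¹)
    Q + J → G (k = 1.00 M⁻¹ s⁻¹)

In the flask, L stands at 40.6 % at 25.0 min, beside the reckoned 39.9 %. S also serves a neighbour, the same flask with [Q] 0.20 M. If Q takes every J, its Q left is 62.5 % and its L left 82.6 %. Putting that L back gives 84.9 %. That neighbour holds 85.5 % of its L at 2.50 min, with J at 0 %.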